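The earlier runs and the new flask are calculated with constants of no real substance, noise included.

- 0.436 d is the quick number for the flask: the G clock, the charge of G divided by the rate at which E is made, which is the time for the E made to match the G charged.

| flask | X | Z | G | J | remark | time |
|---|---|---|---|---|---|---|
| spring | 0.80 M | 0.96 M | 80 mM | 8 mM | run made earlier |  |
| midnight | 0.80 M | 2.2 M | 80 mM | 8 mM | run made earlier |  |
| summer | 1.2 M | 1.44 M | 80 mM | 8 mM | run made earlier |  |
| flask | 0.80 M | 1.44 M | 80 mM | 8.0 mM |  | 15 d |

- spring (time / d: L / %, E / %): 0.104: 30, 1; 0.333: 55, 4; 1.04: 54, 9; 3.00: 28, 34; 10.0: 0, 65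
- midnight (time / d: L / %, E / %): 0.104: 32, 0; 0.333: 48, 12; 1.04: 31, 26; 3.00: 2, 57; 10.0: 2, 56
- summer (time / d: L / %, E / %): 0.104: 33, 2; 0.333: 53, 3; 1.04: 50, 9; 3.00: 21, 39; 10.0: 0, 64

(scatter of a reading: 1.5 percentage points)

- on the list of suspects stand: X + G <-> G + L; J + L <-> D; Z + D -> J + E; G + E -> Q

- time, not beyond 15 d, at which the flask holds most L
- the amount of L, in percent of the X charged, at that time
- earliest time at which at least nineteen twentieths of that best amount are there, in d
- latest time at which they still are, in d

- The summer run shares the flask's charges of Z, G and J but holds more X, so its rate is a reading taken over for the flask: its E climbs from 9 % to 39 % of its X between 1.04 d and 3.00 d, which is 0.184 M/d.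
- On the suspected step G + E → Q, a catalyst deactivation, each E taken costs one G. L comes from X on G, so the flask's making of L should fade near the clock while the way through J goes on.
- The height comes from the highest readings of L, 55 % in the spring run and 48 % in the midnight run. These share the flask's charges of X, G and J, and a straight line in Z gives 52.3 % for the flask.
- The forecast says 0.45 d and 53 %, with the band from 0.29 d to 0.72 d, by “Balancing rise against drain”. The reckoning here lands a little earlier and a little lower.
- The flask gives 53.4 % at 0.454 d, with the band from 0.294 d to 0.694 d.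

    X + G ⇌ G + L (K = 2.60, k = 6.20 × 10⁻⁴ /M/s)
    J + L ⇌ D (K = 7.70 /M, k = 0.0170 /M/s)
    Z + D → J + E (k = 3.30 × 10⁻⁴ /M/s)
    G + E → Q (k = 7.40 × 10⁻⁴ /M/s)

- At 0.114 d the flask makes L 8.02 times faster than it uses it up, each step taken net. At 0.454 d, close to the clock's 0.436 d, about half of the flask's G is left, and at 1.50 d hardly any, 0.00900 %. A neighbour like the flask but charged with 0.032 M of G has, with the rate taken over unchanged, a clock of 0.174 d; its best L is 34.0 %, and 50 % of its X is left at the end.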